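The ten-membered carbocycle (C1–C10, germacrane numbering) is closed at the C2–C3 single bond. C2 is the γ-carbon of the C1=C10–C14 enoate, that is, the free terminus of a carbomethoxy-substituted π-allyl; a nitronate at C3 attacks it under zerovalent palladium, giving the ring and the (E)-enoate in one operation. The nitro group also sets C4 at the outset (organocatalytic Michael addition) and is then removed. The cyclisation precursor is the trans-fused γ-lactone (C6, C7, C11, C12, O) carrying a CH2CH(CH3)CH2NO2 arm on C6 and a CH(OAng)CH2C(CO2Me)=CHCH2OCO2Me arm on C7, assembled by an indium Barbier reaction and a Mitsunobu inversion.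

Key step: step 12

Remarks on the chemistry:
- Locants: C6 (lactone O) and C7 are the ring-fusion carbons, C8 bears the angelate, C10 bears CO2Me (C14), C4 bears CH3 (C15), and C11–C13 are the α-methylene lactone carbons.
- Transient stereocentres: C11 in 21–24 is drawn as the expected trans adduct; C3 in 22 is left undefined (epimer mixture). Both are destroyed later.
- Step 2: (S)-TRIP is the enantiomer expected to give Si-face attack; if the sense proves opposite, the (R)-acid is used.

Step 1
Reactants: 1 (E)-but-2-enal; 2 nitromethane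
Product: 3 (3R)-3-methyl-4-nitrobutanal
Conditions: (S)-α,α-diphenylprolinol trimethylsilyl ether (10 mol%), PhCO2H (20 mol%), MeOH, rt
Reagents that add atoms: none
Why: Iminium-catalysed asymmetric Michael addition; the CPh2(OTMS) group shields one face of the s-trans E-iminium ion of 1, so the nitronate adds to the open face and sets C4 as 3R.

Step 2
Reactants: 3 (3R)-3-methyl-4-nitrobutanal; 4 allenylboronic acid pinacol ester
Product: 5 (4R,6R)-6-methyl-7-nitrohept-1-yn-4-ol
Conditions: (S)-TRIP [(S)-3,3'-bis(2,4,6-triisopropylphenyl)-1,1'-binaphthyl-2,2'-diyl hydrogen phosphate] (10 mol%), 4 Å MS, toluene, −20 °C; aqueous work-up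
Reagents that add atoms: none
Why: Chiral phosphoric acid-catalysed propargylation (SE2' allenylboration through a closed six-membered chair transition state); the catalyst, not the remote C4 centre, selects the Si face of the aldehyde and sets C6 as R under neutral conditions that leave the nitroalkane alone.

Step 3
Reactants: 5 (4R,6R)-6-methyl-7-nitrohept-1-yn-4-ol
Product: 6 (5R)-3-methylidene-5-[(2R)-2-methyl-3-nitropropyl]oxolan-2-one
Conditions: Pd(OAc)2 (5 mol%), dppb (10 mol%), TsOH·H2O (10 mol%), CO (20 atm), toluene, 90 °C
Reagents that add atoms: carbon monoxide, [C-]#[O+]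
Why: Palladium-catalysed cyclocarbonylation of a but-3-yn-1-ol (5-exo carbonylative lactonisation: Pd–H adds to the terminal alkyne with palladium on the internal carbon, CO inserts, and the C6 hydroxyl captures the acyl) gives the α-methylene lactone with C6 untouched.

Step 4
Reactants: 6 (5R)-3-methylidene-5-[(2R)-2-methyl-3-nitropropyl]oxolan-2-one
Product: 8 (5R)-3-(bromomethyl)-5-[(2R)-2-methyl-3-nitropropyl]furan-2(5H)-one, via dibromide 7 (not isolated)
Conditions: Br2, CH2Cl2, 0 °C; then Et3N, 0 °C to rt
Reagents that add atoms: bromine, BrBr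
Why: Bromine addition to the exocyclic alkene followed by E2 dehydrobromination across C7–C11 moves the alkene into the ring and leaves the allylic bromide; the nitroalkane is inert to Br2 and is not appreciably deprotonated by Et3N in CH2Cl2.

Step 5
Reactants: 9 methyl (triphenylphosphoranylidene)acetate; 10 allyl bromide
Product: 12 methyl 2-(triphenylphosphoranylidene)pent-4-enoate, via phosphonium bromide 11 (not isolated)
Conditions: CHCl3, reflux; then 2 M aq NaOH, CH2Cl2, rt
Reagents that add atoms: none
Why: C-Alkylation of the stabilised ylide by the allylic halide, then deprotonation of the phosphonium salt, gives the α-allyl ylide (ylide alkylation).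

Step 6
Reactants: 12 methyl 2-(triphenylphosphoranylidene)pent-4-enoate; 13 glycolaldehyde dimer
Product: 14 methyl (2E)-2-(2-hydroxyethylidene)pent-4-enoate
Conditions: toluene, 80 °C
Reagents that add atoms: none
Why: Wittig olefination with glycolaldehyde released from its dimer; the α-substituted stabilised ylide should give the (E)-enoate (CO2Me trans to CH2OH), which sets the C1=C10 geometry and cannot lactonise.

Step 7
Reactants: 14 methyl (2E)-2-(2-hydroxyethylidene)pent-4-enoate
Product: 15 methyl (2E)-2-{2-[(methoxycarbonyl)oxy]ethylidene}pent-4-enoate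
Conditions: ClCO2Me, pyridine, CH2Cl2, 0 °C
Reagents that add atoms: methyl chloroformate, COC(=O)Cl
Why: Acylation of the primary allylic alcohol (carbonate formation) installs the leaving group for the later π-allyl chemistry at C2.

Step 8
Reactants: 15 methyl (2E)-2-{2-[(methoxycarbonyl)oxy]ethylidene}pent-4-enoate
Product: 16 methyl (2E)-4-[(methoxycarbonyl)oxy]-2-(2-oxoethyl)but-2-enoate
Conditions: OsO4 (2 mol%), NaIO4, 2,6-lutidine, dioxane/H2O, rt; used at once
Reagents that add atoms: osmium tetroxide (catalytic oxygen carrier), O=[Os](=O)(=O)=O; sodium periodate, [Na+].[O-]I(=O)(=O)=O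
Why: Lemieux–Johnson oxidative cleavage; OsO4 dihydroxylates the electron-rich monosubstituted alkene far faster than the trisubstituted ester-conjugated one, and periodate cleaves the diol to the C8 aldehyde.

Step 9
Reactants: 8 (5R)-3-(bromomethyl)-5-[(2R)-2-methyl-3-nitropropyl]furan-2(5H)-one; 16 methyl (2E)-4-[(methoxycarbonyl)oxy]-2-(2-oxoethyl)but-2-enoate
Product: 18 (4R,6R,7R,8S)-8-hydroxy seco-lactone (Barbier adduct), via allylindium bromide 17 (not isolated)
Conditions: In powder, THF/H2O 1:1, rt
Reagents that add atoms: none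
Why: Indium-mediated Barbier allylation; the allylindium adds through its γ-carbon C7 in a closed chair transition state, anti to the C6 substituent (C6/C7 trans) and, because the ring locks the γ-substituent trans to CH2In, with anti C7/C8 topicity (8S), regenerating the α-methylene lactone.

Step 10
Reactants: 18 (4R,6R,7R,8S)-8-hydroxy seco-lactone; 19 angelic acid
Product: 20 (4R,6R,7S,8R)-8-angelate seco-lactone
Conditions: PPh3, DIAD, toluene, 0 °C to rt
Reagents that add atoms: none
Why: Mitsunobu esterification; SN2 displacement of the C8 oxyphosphonium by angelate inverts C8 to the required 8R configuration and installs the ester in one operation, without a base or acyl-transfer catalyst that would isomerise the (Z)-enoate.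

Step 11
Reactants: 20 (4R,6R,7S,8R)-8-angelate seco-lactone
Product: 21 13-(dimethylamino) adduct of 20 (11R)
Conditions: Me2NH (2 M in THF, 1.5 equiv), THF, 0 °C
Reagents that add atoms: dimethylamine, CNC
Why: Aza-Michael addition masks the α-methylene lactone against nitronate, alkyl-radical and stannyl-radical attack; C11 is protonated to the trans adduct and is destroyed again in step 14.

Step 12
Reactants: 21 13-(dimethylamino) adduct (11R)
Product: 22 3-nitro ten-membered lactone (C3 epimers)
Conditions: Pd2(dba)3·CHCl3 (5 mol%), dppe (12 mol%), THF, 50 °C, slow addition of 21 to 0.002 M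
Reagents that add atoms: none
Why: Tsuji–Trost allylic alkylation run as a macrocyclisation: zerovalent palladium ionises the allylic methyl carbonate with loss of CO2, the methoxide so released deprotonates the primary nitroalkane, and the nitronate carbon C3 attacks the π-allyl at C2 anti to palladium. The closest known reaction type is the palladium-catalysed intramolecular allylic alkylation of stabilised carbanions to medium and large carbocycles under neutral carbonate conditions, together with the intermolecular C-allylation of nitronates. The ten-membered ring C1–C10 closes by attack at the allyl terminus remote from the tether, so that C1=C10 lies inside the ring; attack at C10 would give an eight-membered ring with a quaternary carbon and is disfavoured sterically and by the ester. C3 becomes a stereocentre without control, which does not matter because the nitro group is removed in step 13; C4, C6, C7, C8 and C11 are untouched. The step needs C- over O-allylation (O-allylation of nitronates is reversible under palladium), retention of the (E)-enoate (CO2Me stays syn on the η3-allyl because no σ-complex forms at the fully substituted C10) and cyclisation over oligomerisation, which slow addition at high dilution and the trans-fused lactone (holding the C6 and C7 arms close) should secure. The masked lactone leaves the nitronate no competing Michael acceptor, and the acylated C8 oxygen cannot close a six-membered allyl ether.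

Step 13
Reactants: 22 3-nitro ten-membered lactone (C3 epimers)
Product: 23 13-(dimethylamino)-11,13-dihydro target (11R)
Conditions: Bu3SnH (5 equiv), AIBN (0.5 equiv, in portions), toluene, 110 °C
Reagents that add atoms: none
Why: Radical denitration; Bu3Sn• adds to a nitro oxygen, C–N homolysis gives the secondary C3 radical, and hydrogen transfer from Bu3SnH leaves C3 as CH2 with no stereocentre.

Step 14
Reactants: 23 13-(dimethylamino)-11,13-dihydro target (11R)
Product: 25 CNP0510087.1 (target), via ammonium iodide 24 (not isolated)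
Conditions: MeI, MeOH, rt; then aq NaHCO3, EtOAc, rt
Reagents that add atoms: iodomethane, CI (its methyl group is in 24 and leaves again as trimethylamine)
Why: N-Methylation to the quaternary ammonium salt followed by E1cB (Hofmann-type) elimination of trimethylamine through the lactone enolate regenerates the exocyclic C11=C13 alkene without touching the esters.

Compound list
1 | (E)-but-2-enal (crotonaldehyde) | C/C=C/C=O | starting material
2 | nitromethane | C[N+](=O)[O-] | starting material
3 | (3R)-3-methyl-4-nitrobutanal | O=CC[C@@H](C)C[N+](=O)[O-] | intermediate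
4 | allenylboronic acid pinacol ester | C=C=CB1OC(C)(C)C(C)(C)O1 | starting material
5 | (4R,6R)-6-methyl-7-nitrohept-1-yn-4-ol | C#CC[C@H](O)C[C@@H](C)C[N+](=O)[O-] | intermediate
6 | (5R)-3-methylidene-5-[(2R)-2-methyl-3-nitropropyl]oxolan-2-one | C=C1C[C@@H](C[C@@H](C)C[N+](=O)[O-])OC1=O | intermediate
7 | (5R)-3-bromo-3-(bromomethyl)-5-[(2R)-2-methyl-3-nitropropyl]oxolan-2-one (C3 epimers; not isolated) | BrCC1(Br)C[C@@H](C[C@@H](C)C[N+](=O)[O-])OC1=O | intermediate
8 | (5R)-3-(bromomethyl)-5-[(2R)-2-methyl-3-nitropropyl]furan-2(5H)-one | BrCC1=C[C@@H](C[C@@H](C)C[N+](=O)[O-])OC1=O | intermediate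
9 | methyl (triphenylphosphoranylidene)acetate | COC(=O)C=P(c1ccccc1)(c1ccccc1)c1ccccc1 | starting material
10 | allyl bromide | C=CCBr | starting material
11 | [1-(methoxycarbonyl)but-3-en-1-yl]triphenylphosphonium bromide (not isolated) | C=CCC(C(=O)OC)[P+](c1ccccc1)(c1ccccc1)c1ccccc1.[Br-] | intermediate
12 | methyl 2-(triphenylphosphoranylidene)pent-4-enoate | C=CCC(C(=O)OC)=P(c1ccccc1)(c1ccccc1)c1ccccc1 | intermediate
13 | glycolaldehyde dimer (1,4-dioxane-2,5-diol) | OC1COC(O)CO1 | starting material
14 | methyl (2E)-2-(2-hydroxyethylidene)pent-4-enoate | C=CC/C(=C\CO)C(=O)OC | intermediate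
15 | methyl (2E)-2-{2-[(methoxycarbonyl)oxy]ethylidene}pent-4-enoate | C=CC/C(=C\COC(=O)OC)C(=O)OC | intermediate
16 | methyl (2E)-4-[(methoxycarbonyl)oxy]-2-(2-oxoethyl)but-2-enoate | O=CC/C(=C\COC(=O)OC)C(=O)OC | intermediate
17 | {[(5R)-5-[(2R)-2-methyl-3-nitropropyl]-2-oxo-2,5-dihydrofuran-3-yl]methyl}indium dibromide (simplest formulation; not isolated) | Br[In](Br)CC1=C[C@@H](C[C@@H](C)C[N+](=O)[O-])OC1=O | intermediate
18 | methyl (2E)-2-{(2S)-2-hydroxy-2-[(2R,3R)-2-[(2R)-2-methyl-3-nitropropyl]-4-methylidene-5-oxooxolan-3-yl]ethyl}-4-[(methoxycarbonyl)oxy]but-2-enoate | C=C1C(=O)O[C@H](C[C@@H](C)C[N+](=O)[O-])[C@H]1[C@@H](O)C/C(=C\COC(=O)OC)C(=O)OC | intermediate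
19 | angelic acid, (2Z)-2-methylbut-2-enoic acid | C/C=C(/C)C(=O)O | starting material
20 | methyl (2E)-2-{(2R)-2-{[(2Z)-2-methylbut-2-enoyl]oxy}-2-[(2R,3S)-2-[(2R)-2-methyl-3-nitropropyl]-4-methylidene-5-oxooxolan-3-yl]ethyl}-4-[(methoxycarbonyl)oxy]but-2-enoate | C=C1C(=O)O[C@H](C[C@@H](C)C[N+](=O)[O-])[C@H]1[C@@H](C/C(=C\COC(=O)OC)C(=O)OC)OC(=O)/C(C)=C\C | intermediate
21 | methyl (2E)-2-{(2R)-2-{[(2Z)-2-methylbut-2-enoyl]oxy}-2-[(2R,3S,4R)-4-[(dimethylamino)methyl]-2-[(2R)-2-methyl-3-nitropropyl]-5-oxooxolan-3-yl]ethyl}-4-[(methoxycarbonyl)oxy]but-2-enoate | CN(C)C[C@@H]1C(=O)O[C@H](C[C@@H](C)C[N+](=O)[O-])[C@H]1[C@@H](C/C(=C\COC(=O)OC)C(=O)OC)OC(=O)/C(C)=C\C | intermediate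
22 | methyl (1(10)E,4R,6R,7S,8R,11R)-8-(angeloyloxy)-13-(dimethylamino)-3-nitro-11,13-dihydrogermacr-1(10)-en-12,6-olid-14-oate, mixture of C3 epimers | CN(C)C[C@@H]1C(=O)O[C@@H]2C[C@@H](C)C([N+](=O)[O-])C/C=C(/C(=O)OC)C[C@@H](OC(=O)/C(C)=C\C)[C@@H]12 | intermediate
23 | methyl (1(10)E,4S,6R,7S,8R,11R)-8-(angeloyloxy)-13-(dimethylamino)-11,13-dihydrogermacr-1(10)-en-12,6-olid-14-oate | CN(C)C[C@@H]1C(=O)O[C@@H]2C[C@@H](C)CC/C=C(/C(=O)OC)C[C@@H](OC(=O)/C(C)=C\C)[C@@H]12 | intermediate
24 | 13-(trimethylammonio) analogue of 23, iodide (not isolated) | C[N+](C)(C)C[C@@H]1C(=O)O[C@@H]2C[C@@H](C)CC/C=C(/C(=O)OC)C[C@@H](OC(=O)/C(C)=C\C)[C@@H]12.[I-] | intermediate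
25 | CNP0510087.1, methyl (1(10)E,4S,6R,7S,8R)-8-{[(2Z)-2-methylbut-2-enoyl]oxy}germacra-1(10),11(13)-dien-12,6-olid-14-oate | C=C1C(=O)O[C@@H]2C[C@@H](C)CC/C=C(/C(=O)OC)C[C@@H](OC(=O)/C(C)=C\C)[C@@H]12 | target

Total step count: 14.
Longest linear sequence: 10 steps (steps 1–4 then 9–14; the aldehyde branch, steps 5–8, joins at step 9 and is equally long).

Steps most likely to fail

Step 12 (key macrocyclisation). What may go wrong: intermolecular allylation (oligomerisation) or O-allylation outrunning the strained ten-membered C–C closure. The fallback forms the same C2–C3 bond by carbonyl olefination and sets out from 21. A reductive Nef reaction (buffered aq TiCl3, NH4OAc, THF) should convert the CH2NO2 group into the C3 aldehyde F1. Pd(PPh3)4 (catalytic) with PPh3 (1.1 equiv) in THF at high dilution should then turn the allylic carbonate into the allyltriphenylphosphonium methyl carbonate. Its own methoxide forms the ester-conjugated ylide at C2, and intramolecular Wittig olefination with the C3 aldehyde should close the ring as the cyclic dienoate F2 (either C2=C3 geometry serves; C4, now α to the aldehyde, is kept away from added base). Diimide (o-nitrobenzenesulfonylhydrazide, Et3N, CH2Cl2, rt) should then saturate only the disubstituted C2=C3 bond and give 23, so that step 13 is not needed.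

Step 13 (denitration). What may go wrong: slow chain transfer at the unactivated secondary nitro centre, leaving time for stannyl-radical Z-to-E isomerisation of the angelate or thermal loss of dimethylamine at 110 °C. The fallback is ionic and sets out from 22. A Nef reaction (DBU to the nitronate, then buffered aq TiCl3) should give the C3 ketone F3. TsNHNH2 in EtOH should give the tosylhydrazone F4. Reduction with catecholborane (CHCl3, 0 °C) followed by NaOAc·3H2O and warming (collapse of the alkyldiazene with loss of N2) should give 23.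

Step 10 (Mitsunobu angeloylation). What may go wrong: elimination or no displacement at the hindered C8 carbinol with the weakly acidic, bulky angelic acid, or phosphine-induced isomerisation of the angelate. The fallback separates inversion from acylation and sets out from 18. Dimethylamine (as in step 11) should give the masked 8S alcohol F5. Mitsunobu inversion with formic acid (PPh3, DIAD, THF) should give the 8R formate F6. NaHCO3 in MeOH at rt should remove the formyl group and give the 8R alcohol F7. Acylation with the mixed anhydride of angelic acid and 2,4,6-trichlorobenzoyl chloride (Et3N, then toluene, 80 °C, Yamaguchi-type, no DMAP) should give 21.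

Further compounds
F1 | step 12 | C3 aldehyde from Nef reaction of 21: methyl (2E)-2-{(2R)-2-(angeloyloxy)-2-[(2R,3S,4R)-4-[(dimethylamino)methyl]-2-[(2R)-2-methyl-3-oxopropyl]-5-oxooxolan-3-yl]ethyl}-4-[(methoxycarbonyl)oxy]but-2-enoate | CN(C)C[C@@H]1C(=O)O[C@H](C[C@@H](C)C=O)[C@H]1[C@@H](C/C(=C\COC(=O)OC)C(=O)OC)OC(=O)/C(C)=C\C
F2 | step 12 | cyclic dienoate, 2,3-didehydro analogue of 23 (C2=C3 geometry undefined) | CN(C)C[C@@H]1C(=O)O[C@@H]2C[C@@H](C)C=C/C=C(/C(=O)OC)C[C@@H](OC(=O)/C(C)=C\C)[C@@H]12
F3 | step 13 | C3 ketone, 3-oxo analogue of 23 | CN(C)C[C@@H]1C(=O)O[C@@H]2C[C@@H](C)C(=O)C/C=C(/C(=O)OC)C[C@@H](OC(=O)/C(C)=C\C)[C@@H]12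
F4 | step 13 | tosylhydrazone of F3 (C=N geometry undefined) | CN(C)C[C@@H]1C(=O)O[C@@H]2C[C@@H](C)C(=NNS(=O)(=O)c3ccc(C)cc3)C/C=C(/C(=O)OC)C[C@@H](OC(=O)/C(C)=C\C)[C@@H]12
F5 | step 10 | masked 8S alcohol, 13-(dimethylamino) adduct of 18 (11R) | CN(C)C[C@@H]1C(=O)O[C@H](C[C@@H](C)C[N+](=O)[O-])[C@H]1[C@@H](O)C/C(=C\COC(=O)OC)C(=O)OC
F6 | step 10 | 8R formate of the masked seco-lactone | CN(C)C[C@@H]1C(=O)O[C@H](C[C@@H](C)C[N+](=O)[O-])[C@H]1[C@@H](C/C(=C\COC(=O)OC)C(=O)OC)OC=O
F7 | step 10 | masked 8R alcohol (C8 epimer of F5) | CN(C)C[C@@H]1C(=O)O[C@H](C[C@@H](C)C[N+](=O)[O-])[C@H]1[C@H](O)C/C(=C\COC(=O)OC)C(=O)OC
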